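## Retrosynthetic overview

1. Target 22 ⇒ keto-lactol 19, an isomer of 22. C6–C7 is made by carbene-catalysed acyl-anion addition of the lactol-masked enal carbon C6 to the methyl ketone C7, which closes the carbocycle and sets C7. O2–C3 then forms by 6-endo oxa-Michael addition, which closes the pyran (carbocycle first, pyran second, one flask).
2. 19 ⇒ dihydropyranone 8 + enyne 16. C4–C4a is made by acetylide 1,2-addition followed by acid-induced allylic transposition. The temporary dihydropyranone ring is formed first and opened in the last step; it carries C8/C8a and fixes the enal geometry.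
3. 8 ⇒ β-methoxy enone 4 + 2,2-dimethoxypropanal 6. C8–C8a is made by a syn-selective boron aldol, then cyclisation.
4. 16 ⇒ D-isoleucine 9 + diyne 12. C3′ is set by chelation-controlled MeMgBr addition; the E-alkene comes from LiAlH4 reduction.

Assumption: atoms are tracked with the target locants (C1–C8a, side chain C1′–C7′). The (−)-enantiomer of Ipc2BOTf is quoted for step 3 by analogy; if the sense of induction proves opposite, the antipodal borane is used and nothing else changes.

## Route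

Step 1
Reactants: 1 (E)-4-methoxybut-3-en-2-one; 2 formaldehyde (monomer gas from paraformaldehyde)
Product: 4 (E)-1-methoxy-5-[(triethylsilyl)oxy]pent-1-en-3-one, via lithium alkoxide 3 (not isolated)
Conditions: LiN(SiMe3)2 (1.05 equiv), THF, −78 °C; CH2O (g), −78 °C; Et3SiOTf (1.2 equiv), −78 → −40 °C
Reagents that add atoms: triethylsilyl trifluoromethanesulfonate, CC[Si](CC)(CC)OS(=O)(=O)C(F)(F)F
Why: Kinetic enolate hydroxymethylation (formaldehyde aldol) at the only enolisable position, with the lithium aldolate silylated in the flask before it can cyclise; no stereocentre is formed.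

Step 2
Reactants: 5 methyl 2,2-dimethoxypropanoate
Product: 6 2,2-dimethoxypropanal
Conditions: i-Bu2AlH (1.1 equiv), CH2Cl2, −78 °C; aq. KNaC4H4O6
Reagents that add atoms: none
Why: Half-reduction of an α,α-dialkoxy ester, whose chelated tetrahedral aluminate survives at −78 °C and releases the aldehyde only on work-up.

Step 3
Reactants: 4 (E)-1-methoxy-5-[(triethylsilyl)oxy]pent-1-en-3-one; 6 2,2-dimethoxypropanal
Product: 8 (2S,3S)-2-(1,1-dimethoxyethyl)-3-{[(triethylsilyl)oxy]methyl}-2,3-dihydro-4H-pyran-4-one, via syn-aldol adduct 7 (not isolated)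
Conditions: (−)-Ipc2BOTf [(C10H17)2BOSO2CF3] (1.3 equiv), i-Pr2NEt, CH2Cl2, −78 °C; 6, −78 → −20 °C; MeOH, NaH2PO4/Na2HPO4 buffer, H2O2, 0 °C; then pyridinium p-toluenesulfonate (10 mol %), CH2Cl2, 23 °C
Reagents that add atoms: none
Why: Paterson boron aldol in which the (Z)-enol diisopinocampheylborinate reacts through a Zimmerman–Traxler chair to give the syn aldol with reagent-controlled facial selectivity (sets C8 and C8a), followed by acid-catalysed oxa-Michael addition–elimination of methanol to the cis-2,3-disubstituted dihydropyranone.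

Step 4
Reactants: 9 D-isoleucine
Product: 10 (2R,3R)-2-hydroxy-3-methylpentanoic acid
Conditions: NaNO2, 1 M H2SO4, H2O, 0 → 23 °C
Reagents that add atoms: water, O
Why: Diazotisation of an α-amino acid proceeds with net retention through the α-lactone (double inversion), so C4′ and C5′ both come from the chiral pool.

Step 5
Reactants: 10 (2R,3R)-2-hydroxy-3-methylpentanoic acid
Product: 11 (2R,3R)-2-hydroxy-N-methoxy-N,3-dimethylpentanamide
Conditions: MeNH(OMe)·HCl, EDC·HCl, HOBt, N-methylmorpholine, CH2Cl2, 0 → 23 °C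
Reagents that add atoms: N,O-dimethylhydroxylamine hydrochloride, CNOC.Cl
Why: Carbodiimide amidation to the Weinreb amide; the stereocentres are not touched.

Step 6
Reactants: 11 (2R,3R)-2-hydroxy-N-methoxy-N,3-dimethylpentanamide; 12 1,4-bis(trimethylsilyl)buta-1,3-diyne
Product: 14 (6R,7R)-6-hydroxy-7-methyl-1-(trimethylsilyl)nona-1,3-diyn-5-one, via lithium diynide 13 (not isolated)
Conditions: 12, MeLi·LiBr, THF, 23 °C, 3 h; 11, i-PrMgCl (1.0 equiv), THF, −78 °C; mix, −78 → −20 °C; cold 0.5 M HCl to pH 5, used at once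
Reagents that add atoms: none
Why: Desilylative lithiation of the bis-silyl diyne followed by Weinreb ketone synthesis, in which the chelated tetrahedral intermediate prevents over-addition and the pre-formed magnesium alkoxide protects the α-hydroxyl.

Step 7
Reactants: 14 (6R,7R)-6-hydroxy-7-methyl-1-(trimethylsilyl)nona-1,3-diyn-5-one
Product: 15 (5S,6R,7R)-5,7-dimethyl-1-(trimethylsilyl)nona-1,3-diyne-5,6-diol
Conditions: MeMgBr (3.0 equiv), THF, −78 °C; cold 1 M HCl
Reagents that add atoms: methylmagnesium bromide, C[Mg]Br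
Why: Cram-chelate-controlled Grignard 1,2-addition in which the magnesium alkoxide and the ketone oxygen form a five-membered chelate and methyl attacks anti to the sec-butyl group, giving the anti-diol with (5S) configuration (C3′).

Step 8
Reactants: 15 (5S,6R,7R)-5,7-dimethyl-1-(trimethylsilyl)nona-1,3-diyne-5,6-diol
Product: 16 (3E,5S,6R,7R)-5,7-dimethyl-1-(trimethylsilyl)non-3-en-1-yne-5,6-diol
Conditions: LiAlH4 (3 equiv), THF, 0 → 40 °C; aq. KNaC4H4O6
Reagents that add atoms: none
Why: Hydroxyl-directed trans-hydroalumination reduces only the triple bond next to the carbinol and gives the E-alkene, leaving the distal silylalkyne intact.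

Step 9
Reactants: 8 (2S,3S)-2-(1,1-dimethoxyethyl)-3-{[(triethylsilyl)oxy]methyl}-2,3-dihydro-4H-pyran-4-one; 16 (3E,5S,6R,7R)-5,7-dimethyl-1-(trimethylsilyl)non-3-en-1-yne-5,6-diol
Product: 19 1-[(2S,3S)-4-[(3E,5S,6R,7R)-5,6-dihydroxy-5,7-dimethylnon-3-en-1-yn-1-yl]-6-hydroxy-3-(hydroxymethyl)-3,6-dihydro-2H-pyran-2-yl]ethan-1-one, via trilithium acetylide 17 (not isolated), via carbinol adduct 18 (not isolated)
Conditions: 16 (1.3 equiv), MeLi·LiBr (3.0 equiv per 16), THF, −78 → 23 °C; anhydrous CeCl3 (1.5 equiv), −78 °C; 8, −78 °C; then AcOH–THF–H2O 3:1:1, 23 → 40 °C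
Reagents that add atoms: water, O
Why: Acetylide 1,2-addition to the vinylogous ester (Stork–Danheiser type, CeCl3 suppressing enolisation) followed by acid-induced allylic (Ferrier-type) transposition with water to the lactol, while the same acid removes the silyl ether and the ketal; the ring keeps the masked formyl carbon cis to C8a, and C8/C8a are untouched.

Step 10
Reactants: 19 1-[(2S,3S)-4-[(3E,5S,6R,7R)-5,6-dihydroxy-5,7-dimethylnon-3-en-1-yn-1-yl]-6-hydroxy-3-(hydroxymethyl)-3,6-dihydro-2H-pyran-2-yl]ethan-1-one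
Product: 22 (7S,8S,8aS)-3-[(1E,3S,4R,5R)-3,4-dihydroxy-3,5-dimethylhept-1-en-1-yl]-7,8-dihydroxy-7-methyl-1,7,8,8a-tetrahydro-6H-isochromen-6-one, via open-chain enal 20 (not isolated), via alkynyl cyclohexenone 21 (not isolated)
Conditions: 2-(pentafluorophenyl)-6,7-dihydro-5H-pyrrolo[2,1-c][1,2,4]triazol-2-ium tetrafluoroborate (C11H7F5N3·BF4, 20 mol %), i-Pr2NEt (40 mol %), degassed THF (0.02 M), 23 °C; then DBU (0.3 equiv), 40 °C
Reagents that add atoms: none
Why: Proposed new method: ring–chain tautomerism of the lactol releases enal 20, the carbene converts its formyl carbon C6 into a Breslow acyl anion that adds 6-exo to the C7 methyl ketone through a chair with the C8 hydroxyl, the C8a hydroxymethyl and the C7 methyl equatorial (new hydroxyl axial and cis to the C8 hydroxyl, hence 7S) to give 21, whose liberated C1 hydroxyl then closes the pyran by 6-endo 1,6-oxa-Michael addition to the ynenone; the closest known reactions are the carbene-catalysed intramolecular crossed aldehyde–ketone benzoin cyclisation and the base-mediated 6-endo cycloisomerisation of 3-alkynyl-4-(hydroxymethyl)enones.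

## Compound list

1 | (E)-4-methoxybut-3-en-2-one | CO/C=C/C(C)=O | starting material
2 | formaldehyde | C=O | starting material
3 | lithium (E)-5-methoxy-3-oxopent-4-en-1-olate | [Li+].[O-]CCC(=O)/C=C/OC | intermediate
4 | (E)-1-methoxy-5-[(triethylsilyl)oxy]pent-1-en-3-one | CC[Si](CC)(CC)OCCC(=O)/C=C/OC | intermediate
5 | methyl 2,2-dimethoxypropanoate | COC(=O)C(C)(OC)OC | starting material
6 | 2,2-dimethoxypropanal | CC(OC)(OC)C=O | intermediate
7 | (1E,4S,5S)-5-hydroxy-1,6,6-trimethoxy-4-{[(triethylsilyl)oxy]methyl}hept-1-en-3-one | CO/C=C/C(=O)[C@@H](CO[Si](CC)(CC)CC)[C@H](O)C(C)(OC)OC | intermediate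
8 | (2S,3S)-2-(1,1-dimethoxyethyl)-3-{[(triethylsilyl)oxy]methyl}-2,3-dihydro-4H-pyran-4-one | CC(OC)(OC)[C@H]1OC=CC(=O)[C@H]1CO[Si](CC)(CC)CC | intermediate
9 | D-isoleucine, (2R,3R)-2-amino-3-methylpentanoic acid | CC[C@@H](C)[C@@H](N)C(=O)O | starting material
10 | (2R,3R)-2-hydroxy-3-methylpentanoic acid | CC[C@@H](C)[C@@H](O)C(=O)O | intermediate
11 | (2R,3R)-2-hydroxy-N-methoxy-N,3-dimethylpentanamide | CC[C@@H](C)[C@@H](O)C(=O)N(C)OC | intermediate
12 | 1,4-bis(trimethylsilyl)buta-1,3-diyne | C[Si](C)(C)C#CC#C[Si](C)(C)C | starting material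
13 | lithium 4-(trimethylsilyl)buta-1,3-diyn-1-ide | [Li+].[C-]#CC#C[Si](C)(C)C | intermediate
14 | (6R,7R)-6-hydroxy-7-methyl-1-(trimethylsilyl)nona-1,3-diyn-5-one | CC[C@@H](C)[C@@H](O)C(=O)C#CC#C[Si](C)(C)C | intermediate
15 | (5S,6R,7R)-5,7-dimethyl-1-(trimethylsilyl)nona-1,3-diyne-5,6-diol | CC[C@@H](C)[C@@H](O)[C@@](C)(O)C#CC#C[Si](C)(C)C | intermediate
16 | (3E,5S,6R,7R)-5,7-dimethyl-1-(trimethylsilyl)non-3-en-1-yne-5,6-diol | CC[C@@H](C)[C@@H](O)[C@@](C)(O)/C=C/C#C[Si](C)(C)C | intermediate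
17 | trilithium (3E,5S,6R,7R)-5,7-dimethylnon-3-en-1-yn-1-ide-5,6-diolate | CC[C@@H](C)[C@@H]([O-])[C@@](C)([O-])/C=C/C#[C-].[Li+].[Li+].[Li+] | intermediate
18 | (2S,3S)-2-(1,1-dimethoxyethyl)-4-[(3E,5S,6R,7R)-5,6-dihydroxy-5,7-dimethylnon-3-en-1-yn-1-yl]-3-{[(triethylsilyl)oxy]methyl}-3,4-dihydro-2H-pyran-4-ol (C-4 epimers, formed as its alkoxide) | CC(OC)(OC)[C@H]1OC=CC(O)(C#C/C=C/[C@](C)(O)[C@H](O)[C@H](C)CC)[C@H]1CO[Si](CC)(CC)CC | intermediate
19 | 1-[(2S,3S)-4-[(3E,5S,6R,7R)-5,6-dihydroxy-5,7-dimethylnon-3-en-1-yn-1-yl]-6-hydroxy-3-(hydroxymethyl)-3,6-dihydro-2H-pyran-2-yl]ethan-1-one (anomers) | CC(=O)[C@H]1OC(O)C=C(C#C/C=C/[C@](C)(O)[C@H](O)[C@H](C)CC)[C@H]1CO | intermediate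
20 | (2E,4S,5S)-3-[(3E,5S,6R,7R)-5,6-dihydroxy-5,7-dimethylnon-3-en-1-yn-1-yl]-5-hydroxy-4-(hydroxymethyl)-6-oxohept-2-enal (formyl cis to C4) | O=C/C=C(/C#C/C=C/[C@](C)(O)[C@H](O)[C@H](C)CC)[C@@H](CO)[C@H](O)C(C)=O | intermediate
21 | (4S,5S,6S)-3-[(3E,5S,6R,7R)-5,6-dihydroxy-5,7-dimethylnon-3-en-1-yn-1-yl]-5,6-dihydroxy-4-(hydroxymethyl)-6-methylcyclohex-2-en-1-one | O=C1C=C(C#C/C=C/[C@](C)(O)[C@H](O)[C@H](C)CC)[C@@H](CO)[C@H](O)[C@]1(C)O | intermediate
22 | (7S,8S,8aS)-3-[(1E,3S,4R,5R)-3,4-dihydroxy-3,5-dimethylhept-1-en-1-yl]-7,8-dihydroxy-7-methyl-1,7,8,8a-tetrahydro-6H-isochromen-6-one | CC[C@@H](C)[C@@H](O)[C@@](C)(O)/C=C/C1=CC2=CC(=O)[C@@](C)(O)[C@@H](O)[C@@H]2CO1 | target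

## Step count and risks

Total steps: 10. Longest linear sequence: 7 (steps 4, 5, 6, 7, 8, 9, 10). The core branch is steps 1, 3, 9, 10, with step 2 feeding step 3.

Steps most likely to fail:

**Step 10.** The Breslow intermediate of a conjugated ynenal may instead undergo homoenolate protonation and redox lactonisation with one of the free hydroxyls, and C7 selectivity rests on substrate control. The fallback sets out from 19 and comes back at 21. 19 is treated with SmI2 (samarium diiodide, divalent samarium, 3 equiv) in THF/t-BuOH at −78 °C. The ketyl of the formyl group of the open form couples with the C7 ketone in a pinacol cyclisation to give the cyclohexenetriol F1. MnO2 in CH2Cl2 then oxidises only the allylic C6 carbinol of F1 and delivers 21. 21 is closed to 22 with DBU, or with AgOTf (5 mol %), as in the second half of step 10.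

**Step 9.** A trilithiated nucleophile must add cleanly to a hindered vinylogous ester. One acid treatment must then effect transposition, desilylation and ketal hydrolysis without isomerising the enal or ionising the tertiary allylic alcohol. The fallback sets out from 16 and comes back at 19. 16 is silylated with Et3SiOTf and 2,6-lutidine to the bis(triethylsilyl) ether F2. MeLi·LiBr (1.05 equiv) cleaves only the alkynyl–silicon bond and gives the monolithium acetylide F3. F3 with CeCl3 adds to 8 to give the carbinol F4. Aqueous AcOH/THF at 40 °C, in two stages if needed, then removes the three triethylsilyl groups and the ketal, effects the transposition, and gives 19.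

**Step 3.** The β-silyloxy boron enolate may eliminate, the hindered aldehyde 6 may react slowly, and the enantioselectivity of Ipc enolates is moderate. The fallback sets out from 4 and comes back at 8. 4 is enolised with Et3SiOTf and Et3N to the (1E,3Z)-diene F5. F5 undergoes an endo-selective hetero-Diels–Alder reaction with 6, catalysed by the tridentate Schiff-base complex CrCl(L) (5 mol %, trivalent chromium, 4 Å sieves), where L is the dianion of (1S,2R)-1-{[3-(1-adamantyl)-2-hydroxy-5-methylbenzylidene]amino}indan-2-ol; the antipodal ligand is used if the sense of induction requires it. This gives the cycloadduct F6. CF3CO2H (cat.) in CH2Cl2 then removes methanol and the enol silyl group to give 8.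

Further compounds

F1 | step 10 | 3-[(3E,5S,6R,7R)-5,6-dihydroxy-5,7-dimethylnon-3-en-1-yn-1-yl]-4-(hydroxymethyl)-6-methylcyclohex-2-ene-1,5,6-triol (ring centres C-4, C-5, C-6 as in 21; C-1 epimers) | OC1C=C(C#C/C=C/[C@](C)(O)[C@H](O)[C@H](C)CC)[C@@H](CO)[C@H](O)[C@]1(C)O
F2 | step 9 | (3E,5S,6R,7R)-5,7-dimethyl-5,6-bis[(triethylsilyl)oxy]-1-(trimethylsilyl)non-3-en-1-yne | CC[C@@H](C)[C@@H](O[Si](CC)(CC)CC)[C@@](C)(O[Si](CC)(CC)CC)/C=C/C#C[Si](C)(C)C
F3 | step 9 | lithium (3E,5S,6R,7R)-5,7-dimethyl-5,6-bis[(triethylsilyl)oxy]non-3-en-1-yn-1-ide | CC[C@@H](C)[C@@H](O[Si](CC)(CC)CC)[C@@](C)(O[Si](CC)(CC)CC)/C=C/C#[C-].[Li+]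
F4 | step 9 | (2S,3S)-2-(1,1-dimethoxyethyl)-4-{(3E,5S,6R,7R)-5,7-dimethyl-5,6-bis[(triethylsilyl)oxy]non-3-en-1-yn-1-yl}-3-{[(triethylsilyl)oxy]methyl}-3,4-dihydro-2H-pyran-4-ol (C-4 epimers) | CC(OC)(OC)[C@H]1OC=CC(O)(C#C/C=C/[C@](C)(O[Si](CC)(CC)CC)[C@H](O[Si](CC)(CC)CC)[C@H](C)CC)[C@H]1CO[Si](CC)(CC)CC
F5 | step 3 | (1E,3Z)-1-methoxy-3,5-bis[(triethylsilyl)oxy]penta-1,3-diene | CO/C=C/C(O[Si](CC)(CC)CC)=C/CO[Si](CC)(CC)CC
F6 | step 3 | (2S,3S)-2-(1,1-dimethoxyethyl)-6-methoxy-4-[(triethylsilyl)oxy]-3-{[(triethylsilyl)oxy]methyl}-3,6-dihydro-2H-pyran (C-6 epimers) | CC(OC)(OC)[C@H]1OC(OC)C=C(O[Si](CC)(CC)CC)[C@H]1CO[Si](CC)(CC)CC
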